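At early times the north-west run, with less free catalyst, starts slowly: target reads 2 % at 0.833 h, then 9 % at 1.50 h. So you should suspect that something builds up before target appears.

| setting | north | north-west | flask |
|---|---|---|---|
| substrate | 44 mM | 44 mM | 44 mM |
| reagent | 41.8 mM | 41.8 mM | 41.8 mM |
| free catalyst | 0.88 mM | 0.59 mM | 0.88 mM |
| remark | the very flask that is asked about, followed so far | run made earlier |  |
| time |  |  | 40 h |

| run | time / h | target / % |
|---|---|---|
| north | 5.00 | 26 |
| north | 15.0 | 33 |
| north | 25.0 | 33 |
| north | 40.0 | 32 |
| north-west | 0.833 | 2 |
| north-west | 1.50 | 9 |
| north-west | 2.50 | 13 |
| north-west | 3.00 | 11 |

(scatter of a reading: 1.5 percentage points)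

- autumn: at 40 h add reagent, 100 % of the amount charged, then wait 20 h
- noon: at 40 h take out 90 % of the target then present, then wait 20 h
- midnight: at 40 h add free catalyst, 100 % of the amount charged, then wait 20 h
- summer: change nothing and wait 20 h more

- what is taken out of target is counted as made
- what was read earlier has a scatter of 1.5 percentage points, one standard deviation
- additions bring no volume worth counting

1. target, in percent of the substrate first charged, at 40 h
2. the remedy with the largest gain of target, or "none" below 2 percentage points (autumn / noon / midnight / summer / none)
3. target present, with what was taken out counted in, in percent of the substrate first charged, after midnight
4. target present, with what was taken out counted in, in percent of the substrate first charged, after summer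

In the middle of the north flask, with c(free catalyst) at 0.88 mM, target reaches 26 % by 5.00 h. The last three readings average 32.7 % and differ by less than the scatter allows, so you are looking at a plateau. Treat the rise as a step response: the gap left at 5.00 h gives a time constant of about 3.15 h. By 40 h, about 12.7 time constants have passed, so I expect summer to add nothing.

At the plateau of the north run, a reading of about 67.3 % of the substrate charge has not become target. The readings cannot prove why, but I judge that the catalyst has stopped working (catalyst deactivation) and that no balance has been reached. On that view I expect no gain from reagent or from removal of target, and I expect a gain from fresh catalyst.

To size that remedy, take 0.485, the conversion odds of one catalyst charge: target divided by the part of the substrate charge that has not become target. Substrate and reagent are charged nearly equal, so if the rate is proportional to both, it falls with the square of what remains, and the odds then grow in step with the catalyst work delivered. On that assumption, midnight delivers that work a second time. I therefore expect odds of 0.970, which means 49.2 % target.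

The forecast gives 32.7 % now, 32.8 % after summer and 47 % after midnight, and it chooses midnight; my midnight figure stands a little higher. Its ground, given as a judgement: “Fresh catalyst should then repeat the earlier progress on the depleted mixture”.

The flask gives 33.4 % at 40 h, 33.4 % after summer and 48.9 % after midnight. The best remedy is midnight, with a gain of 16 percentage points.

    reagent + catalyst intermediate → free catalyst + target (k = 0.250 /M/s)
    free catalyst + open intermediate ⇌ catalyst intermediate (K = 12.0 /M, k = 0.870 /M/s)
    substrate + free catalyst → free catalyst + open intermediate (k = 0.550 /M/s)
    substrate + reagent → uncatalysed product (k = 0.00200 /M/s)
    free catalyst → spent catalyst (k = 1.00 × 10⁻⁴ /s)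

After midnight the north flask's odds are 0.957, against the doubled 0.970. Now take the neighbour flask with 100 mM of reagent and, as a rough reckoning, scale 0.485 by the reagent charge: that gives odds of 1.16, so 53.7 % target. That flask gives 49.1 %, less than reckoned. It ends with 32.8 % of its substrate as uncatalysed product, where the north flask ends with 17.8 %.

Readings and results were computed with constants of no real substance, noise included.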